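**Assumption:** 3-ethoxycyclobutan-1-one and the triisopropylsilyl ether of 4-bromophenol are taken as catalogue compounds; the silyl group is a protecting group on 4-bromophenol.

## Retrosynthetic overview

1. Target ⇐ global desilylation; the C2–aryl bond (aryl axial, trans to the C4 oxygen and the C6 side chain) ⇐ nickel-hydride hydroarylation of a 4-silyloxy-3,4-dihydro-2H-pyran with a guaiacyl bromide made from catechol.
2. Dihydropyran ⇐ cis-selective 1,2-reduction and silylation of a 2-substituted 2,3-dihydro-4H-pyran-4-one.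
3. Key step: ring expansion of 3-ethoxycyclobutanone. The C=O of an (R)-2-silyloxy-3-arylpropanal is inserted into its C2–C3 bond (four-membered carbocycle → six-membered oxacycle) under Felkin control.
4. Aldehyde ⇐ (R)-methyl glycidate opened at C3 by the Grignard reagent of protected 4-bromophenol, then silylation and half-reduction.
5. Ring order: only the oxane ring is built, in the ring-expansion step; both benzene rings are bought.

## Route

Step 1
Reactants: 1 (4-bromophenoxy)tri(propan-2-yl)silane; 2 methyl (2R)-oxirane-2-carboxylate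
Product: 4 methyl (2R)-2-hydroxy-3-{4-[tri(propan-2-yl)silyloxy]phenyl}propanoate, via aryl Grignard reagent 3 (not isolated)
Conditions: Mg, THF, 40 °C; then CuI (10 mol %), 2, THF, −40 → −20 °C; aq. NH4Cl
Reagents that add atoms: none
Why: Copper-catalysed Grignard opening of an epoxide: the arylcopper species from 3 attacks the unsubstituted C3 of the glycidate in an SN2 manner faster than the ester is attacked at −40 °C, and C2 is not touched, so its R configuration is carried into 4.

Step 2
Reactants: 4 methyl (2R)-2-hydroxy-3-{4-[tri(propan-2-yl)silyloxy]phenyl}propanoate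
Product: 5 methyl (2R)-2-[tert-butyl(dimethyl)silyloxy]-3-{4-[tri(propan-2-yl)silyloxy]phenyl}propanoate
Conditions: TBSCl, imidazole, DMF, 23 °C
Reagents that add atoms: tert-butyl(chloro)dimethylsilane (TBSCl), CC(C)(C)[Si](C)(C)Cl
Why: Imidazole-promoted silylation of a secondary alcohol; no stereocentre is involved.

Step 3
Reactants: 5 methyl (2R)-2-[tert-butyl(dimethyl)silyloxy]-3-{4-[tri(propan-2-yl)silyloxy]phenyl}propanoate
Product: 6 (2R)-2-[tert-butyl(dimethyl)silyloxy]-3-{4-[tri(propan-2-yl)silyloxy]phenyl}propanal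
Conditions: iBu2AlH (1.1 equiv), CH2Cl2, −78 °C; MeOH, then aq. potassium sodium tartrate
Reagents that add atoms: none
Why: Partial reduction of an ester by DIBAL-H: the aluminium hemiacetal of the α-silyloxy ester is stable at −78 °C and releases the aldehyde only on work-up, without epimerising the α-stereocentre.

Step 4
Reactants: 6 (2R)-2-[tert-butyl(dimethyl)silyloxy]-3-{4-[tri(propan-2-yl)silyloxy]phenyl}propanal; 7 3-ethoxycyclobutan-1-one
Product: 9 (2S)-2-[(1R)-1-[tert-butyl(dimethyl)silyloxy]-2-{4-[tri(propan-2-yl)silyloxy]phenyl}ethyl]-2,3-dihydro-4H-pyran-4-one, via 6-ethoxyoxan-4-one adduct 8 (not isolated)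
Conditions: BF3·OEt2 (2 equiv), CH2Cl2, −45 → 0 °C
Reagents that add atoms: none
Why: Lewis-acid ring expansion of a 3-alkoxycyclobutanone by insertion of an aldehyde C=O (a stepwise, zwitterionic formal [4+2] annulation): BF3 opens 7 between C2 and C3 to a boron enolate carrying an ethoxy-stabilised cation, the enolate carbon adds to 6 under Felkin–Anh control anti to the α-silyloxy group (as in BF3-mediated Mukaiyama aldol additions) and so sets the new ring carbon as S, the aldolate oxygen closes onto the cationic carbon to give 8, and 8 loses ethanol to the vinylogous ester 9.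

Step 5
Reactants: 9 (2S)-2-[(1R)-1-[tert-butyl(dimethyl)silyloxy]-2-{4-[tri(propan-2-yl)silyloxy]phenyl}ethyl]-2,3-dihydro-4H-pyran-4-one
Product: 10 (2S,4S)-2-[(1R)-1-[tert-butyl(dimethyl)silyloxy]-2-{4-[tri(propan-2-yl)silyloxy]phenyl}ethyl]-3,4-dihydro-2H-pyran-4-ol
Conditions: NaBH4, CeCl3·7H2O, MeOH/CH2Cl2, −78 °C
Reagents that add atoms: none
Why: Luche reduction (1,2-selective): hydride attacks the half-chair enone, whose C2 side chain is pseudo-equatorial, along the axial trajectory and gives the pseudo-equatorial alcohol cis to the side chain (4S).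

Step 6
Reactants: 10 (2S,4S)-2-[(1R)-1-[tert-butyl(dimethyl)silyloxy]-2-{4-[tri(propan-2-yl)silyloxy]phenyl}ethyl]-3,4-dihydro-2H-pyran-4-ol
Product: 11 (2S,4S)-4-[tert-butyl(dimethyl)silyloxy]-2-[(1R)-1-[tert-butyl(dimethyl)silyloxy]-2-{4-[tri(propan-2-yl)silyloxy]phenyl}ethyl]-3,4-dihydro-2H-pyran
Conditions: TBSCl, imidazole, DMF, 23 °C
Reagents that add atoms: tert-butyl(chloro)dimethylsilane (TBSCl), CC(C)(C)[Si](C)(C)Cl
Why: Imidazole-promoted silylation under non-acidic conditions, which the acid-labile 4-hydroxy enol ether tolerates; no stereocentre is changed.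

Step 7
Reactants: 12 benzene-1,2-diol (catechol)
Product: 13 2-methoxyphenol
Conditions: MeI (1.0 equiv), Li2CO3, DMF, 50 °C
Reagents that add atoms: iodomethane, CI
Why: Williamson ether synthesis held at the mono-ether stage: the weak base Li2CO3 deprotonates catechol (the stronger acid) in preference to 13 and only one equivalent of MeI is used.

Step 8
Reactants: 13 2-methoxyphenol
Product: 14 4-bromo-2-methoxyphenol
Conditions: NBS (1.0 equiv), MeCN, 0 °C
Reagents that add atoms: N-bromosuccinimide, O=C1CCC(=O)N1Br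
Why: Electrophilic aromatic bromination: the free hydroxyl is the strongest activating group and directs bromine to its unhindered para position.

Step 9
Reactants: 14 4-bromo-2-methoxyphenol
Product: 15 (4-bromo-2-methoxyphenoxy)tri(propan-2-yl)silane
Conditions: TIPSCl, imidazole, DMF, 23 °C
Reagents that add atoms: chlorotri(propan-2-yl)silane (TIPSCl), CC(C)[Si](Cl)(C(C)C)C(C)C
Why: Imidazole-promoted silylation of the phenol; the triisopropylsilyl ether withstands the basic conditions of the coupling step.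

Step 10
Reactants: 11 (2S,4S)-4-[tert-butyl(dimethyl)silyloxy]-2-[(1R)-1-[tert-butyl(dimethyl)silyloxy]-2-{4-[tri(propan-2-yl)silyloxy]phenyl}ethyl]-3,4-dihydro-2H-pyran; 15 (4-bromo-2-methoxyphenoxy)tri(propan-2-yl)silane
Product: 16 (2S,4R,6S)-4-[tert-butyl(dimethyl)silyloxy]-6-[(1R)-1-[tert-butyl(dimethyl)silyloxy]-2-{4-[tri(propan-2-yl)silyloxy]phenyl}ethyl]-2-{3-methoxy-4-[tri(propan-2-yl)silyloxy]phenyl}oxane
Conditions: 15 (1.5 equiv), NiBr2·DME (10 mol %; DME = 1,2-dimethoxyethane), 4,4′-di-tert-butyl-2,2′-bipyridine (12 mol %), (EtO)2MeSiH (2.5 equiv), K3PO4 (2.5 equiv), DMA/THF, 30 °C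
Reagents that add atoms: none
Why: Proposed new method: a bipyridine-ligated Ni–H species formed from the nickel bromide and the silane adds across the enol ether of 11 and, through reversible insertion, settles on the oxygen-stabilised α-alkoxyalkyl nickel at C6; the aryl bromide 15 then enters by oxidative addition, and the alkyl(aryl)nickel intermediate, which can equilibrate through the anomeric radical, forms the C–aryl bond on the axial face of the chair that keeps the C4 silyloxy group and the side chain equatorial, so the aryl group ends up trans to both (2S in 16). The closest known reactions are nickel-hydride α-selective hydroarylation and hydroalkylation of enol ethers, enamides and glycals with organic halides and the axial-selective nickel-catalysed arylation of glycosyl halides; what has not been shown is a non-carbohydrate 4-silyloxy-2-alkyl dihydropyran with an electron-rich aryl bromide, where the 1,3- and 1,5-relationships are both set in this step.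

Step 11
Reactants: 16 (2S,4R,6S)-4-[tert-butyl(dimethyl)silyloxy]-6-[(1R)-1-[tert-butyl(dimethyl)silyloxy]-2-{4-[tri(propan-2-yl)silyloxy]phenyl}ethyl]-2-{3-methoxy-4-[tri(propan-2-yl)silyloxy]phenyl}oxane
Product: 17 (2S,4R,6S)-2-(4-hydroxy-3-methoxyphenyl)-6-[(1R)-1-hydroxy-2-(4-hydroxyphenyl)ethyl]oxan-4-ol
Conditions: Bu4NF/AcOH (1:1, 6 equiv), THF, 0 → 23 °C
Reagents that add atoms: none
Why: Fluoride-induced cleavage of all four silyl ethers (Si–F bond formation); acetic acid keeps the medium near neutral so that neither phenoxide nor acid is present to open the benzylic C2–O bond, and no stereocentre is touched.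

## Compound list

1 | (4-bromophenoxy)tri(propan-2-yl)silane | Brc1ccc(O[Si](C(C)C)(C(C)C)C(C)C)cc1 | starting material
2 | methyl (2R)-oxirane-2-carboxylate | COC(=O)[C@H]1CO1 | starting material
3 | {4-[tri(propan-2-yl)silyloxy]phenyl}magnesium bromide | Br[Mg]c1ccc(O[Si](C(C)C)(C(C)C)C(C)C)cc1 | intermediate
4 | methyl (2R)-2-hydroxy-3-{4-[tri(propan-2-yl)silyloxy]phenyl}propanoate | COC(=O)[C@H](O)Cc1ccc(O[Si](C(C)C)(C(C)C)C(C)C)cc1 | intermediate
5 | methyl (2R)-2-[tert-butyl(dimethyl)silyloxy]-3-{4-[tri(propan-2-yl)silyloxy]phenyl}propanoate | COC(=O)[C@H](O[Si](C)(C)C(C)(C)C)Cc1ccc(O[Si](C(C)C)(C(C)C)C(C)C)cc1 | intermediate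
6 | (2R)-2-[tert-butyl(dimethyl)silyloxy]-3-{4-[tri(propan-2-yl)silyloxy]phenyl}propanal | O=C[C@H](O[Si](C)(C)C(C)(C)C)Cc1ccc(O[Si](C(C)C)(C(C)C)C(C)C)cc1 | intermediate
7 | 3-ethoxycyclobutan-1-one | CCOC1CC(=O)C1 | starting material
8 | (2S,6RS)-2-[(1R)-1-[tert-butyl(dimethyl)silyloxy]-2-{4-[tri(propan-2-yl)silyloxy]phenyl}ethyl]-6-ethoxyoxan-4-one | CCOC1CC(=O)C[C@@H]([C@H](O[Si](C)(C)C(C)(C)C)Cc2ccc(O[Si](C(C)C)(C(C)C)C(C)C)cc2)O1 | intermediate
9 | (2S)-2-[(1R)-1-[tert-butyl(dimethyl)silyloxy]-2-{4-[tri(propan-2-yl)silyloxy]phenyl}ethyl]-2,3-dihydro-4H-pyran-4-one | O=C1C[C@@H]([C@H](O[Si](C)(C)C(C)(C)C)Cc2ccc(O[Si](C(C)C)(C(C)C)C(C)C)cc2)OC=C1 | intermediate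
10 | (2S,4S)-2-[(1R)-1-[tert-butyl(dimethyl)silyloxy]-2-{4-[tri(propan-2-yl)silyloxy]phenyl}ethyl]-3,4-dihydro-2H-pyran-4-ol | C1=C[C@@H](O)C[C@@H]([C@H](O[Si](C)(C)C(C)(C)C)Cc2ccc(O[Si](C(C)C)(C(C)C)C(C)C)cc2)O1 | intermediate
11 | (2S,4S)-4-[tert-butyl(dimethyl)silyloxy]-2-[(1R)-1-[tert-butyl(dimethyl)silyloxy]-2-{4-[tri(propan-2-yl)silyloxy]phenyl}ethyl]-3,4-dihydro-2H-pyran | C1=C[C@@H](O[Si](C)(C)C(C)(C)C)C[C@@H]([C@H](O[Si](C)(C)C(C)(C)C)Cc2ccc(O[Si](C(C)C)(C(C)C)C(C)C)cc2)O1 | intermediate
12 | benzene-1,2-diol (catechol) | Oc1ccccc1O | starting material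
13 | 2-methoxyphenol | COc1ccccc1O | intermediate
14 | 4-bromo-2-methoxyphenol | COc1cc(Br)ccc1O | intermediate
15 | (4-bromo-2-methoxyphenoxy)tri(propan-2-yl)silane | COc1cc(Br)ccc1O[Si](C(C)C)(C(C)C)C(C)C | intermediate
16 | (2S,4R,6S)-4-[tert-butyl(dimethyl)silyloxy]-6-[(1R)-1-[tert-butyl(dimethyl)silyloxy]-2-{4-[tri(propan-2-yl)silyloxy]phenyl}ethyl]-2-{3-methoxy-4-[tri(propan-2-yl)silyloxy]phenyl}oxane | COc1cc([C@@H]2C[C@@H](O[Si](C)(C)C(C)(C)C)C[C@@H]([C@H](O[Si](C)(C)C(C)(C)C)Cc3ccc(O[Si](C(C)C)(C(C)C)C(C)C)cc3)O2)ccc1O[Si](C(C)C)(C(C)C)C(C)C | intermediate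
17 | (2S,4R,6S)-2-(4-hydroxy-3-methoxyphenyl)-6-[(1R)-1-hydroxy-2-(4-hydroxyphenyl)ethyl]oxan-4-ol | COc1cc([C@@H]2C[C@@H](O)C[C@@H]([C@H](O)Cc3ccc(O)cc3)O2)ccc1O | target

## Step count and risks

Total step count: 11. Longest linear sequence: 8 steps (steps 1 to 6, then 10 and 11).

The three steps most likely to fail are steps 4, 10 and 11.

Step 4 may give only modest Felkin selectivity, the unsubstituted cyclobutanone may open sluggishly, or a silyl ether may be lost to BF3 on warming. The fallback sets out from 6. BF3·OEt2-mediated Mukaiyama aldol addition of trans-1-methoxy-3-(trimethylsilyloxy)buta-1,3-diene (CH2Cl2, −78 °C) gives the Felkin β-hydroxy enone F1. Trifluoroacetic acid (CH2Cl2, 0 °C) then closes F1 by oxa-Michael addition and loss of methanol (the classical diene–aldehyde cyclocondensation). It comes back to the route at 9.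

Step 10, the proposed new step, may place nickel at C5 and lose the C4 silyloxy group by β-elimination, or may simply reduce the electron-rich bromide. The fallback uses known chemistry and sets out from 11. Benzenesulfinic acid (CaCl2, CH2Cl2, 23 °C) adds across the enol ether to give the anomeric phenyl sulfone F2. Separately, 15 and Mg (THF) give the aryl Grignard reagent F3, which ZnBr2 converts into the arylzinc bromide F4. F4 (THF, 23 °C) ionises the sulfone of F2 and delivers the aryl group axially to the oxocarbenium ion, the established substitution of 2-sulfonyl cyclic ethers by organozinc reagents, which is 2,6-trans selective. It comes back to the route at 16.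

Step 11 may stall at the hindered secondary silyl ethers, and forcing it risks opening the benzylic C2–O bond once the para-hydroxyphenyl group is free, with re-closure to the 2,6-cis isomer. The fallback sets out from 16 and unmasks in two stages. HF·pyridine buffered with pyridine (THF, 0 → 23 °C) removes only the two alkyl silyl ethers and gives the diol F5, in which both phenols are still silylated. Bu4NF/AcOH (THF, 0 °C, a few minutes) then cleaves the two aryl silyl ethers, so the para-phenol is free only in the last, cold, buffered operation. It comes back to the route at 17.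

## Further compounds

F1 | step 4 | (1E,5S,6R)-6-[tert-butyl(dimethyl)silyloxy]-5-hydroxy-1-methoxy-7-{4-[tri(propan-2-yl)silyloxy]phenyl}hept-1-en-3-one | CO/C=C/C(=O)C[C@H](O)[C@H](O[Si](C)(C)C(C)(C)C)Cc1ccc(O[Si](C(C)C)(C(C)C)C(C)C)cc1
F2 | step 10 | (2RS,4S,6S)-2-(benzenesulfonyl)-4-[tert-butyl(dimethyl)silyloxy]-6-[(1R)-1-[tert-butyl(dimethyl)silyloxy]-2-{4-[tri(propan-2-yl)silyloxy]phenyl}ethyl]oxane | O=S(=O)(c1ccccc1)C1C[C@@H](O[Si](C)(C)C(C)(C)C)C[C@@H]([C@H](O[Si](C)(C)C(C)(C)C)Cc2ccc(O[Si](C(C)C)(C(C)C)C(C)C)cc2)O1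
F3 | step 10 | {3-methoxy-4-[tri(propan-2-yl)silyloxy]phenyl}magnesium bromide | COc1cc([Mg]Br)ccc1O[Si](C(C)C)(C(C)C)C(C)C
F4 | step 10 | bromo{3-methoxy-4-[tri(propan-2-yl)silyloxy]phenyl}zinc | COc1cc([Zn]Br)ccc1O[Si](C(C)C)(C(C)C)C(C)C
F5 | step 11 | (2S,4R,6S)-6-[(1R)-1-hydroxy-2-{4-[tri(propan-2-yl)silyloxy]phenyl}ethyl]-2-{3-methoxy-4-[tri(propan-2-yl)silyloxy]phenyl}oxan-4-ol | COc1cc([C@@H]2C[C@@H](O)C[C@@H]([C@H](O)Cc3ccc(O[Si](C(C)C)(C(C)C)C(C)C)cc3)O2)ccc1O[Si](C(C)C)(C(C)C)C(C)C
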